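## Retrosynthetic overview

1. The ten-membered carbocycle is closed last, at C3–C4, by a copper(I)-mediated coupling of a C3 (Z)-alkenyl iodide with a C4 alkenylstannane; the stannane comes from O15-directed trans-hydrostannation of a C4≡C5 alkyne.
2. The strategy rests on the trans C1–C10 oxirane of the ten-membered ring: C10 carries C14 (methyl), C9 and C1, with C9 anti to C2, so it is the epoxide of an E-trisubstituted C1=C10 alkene.
3. That alkene is made by syn-methylalumination of a terminal C10≡C1 alkyne and Pd/Zn coupling of the C1 alkenylalane with (Z)-(2-bromovinyl)trimethylsilane (C10–C14 and C1–C2 in one flask; silicon masks the later C3 iodide).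
4. The alkyne (C5–C9 with C6, C7, C8) comes from an Evans syn-aldol of a butynediol-derived ynal (C6–C7) and an asymmetric allenylboration (C8–C9).
5. Ring order: oxirane (Shi epoxidation), then γ-lactone (oxidative lactonisation of the C6/C12 diol, before O15 is unmasked), then the ten-membered ring.

Key step: step 14

Assumption: atoms carry germacrane numbers (ring C1–C10, lactone carbons C11–C13, methyl C14, hydroxymethyl C15); B-allenyldiisopinocampheylborane is taken to show the facial preference of the corresponding allylborane, and the D-fructose-derived Shi ketone the (R,R) sense it shows with other E-alkenes.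

## Route

Step 1
Reactants: 1 2-butyne-1,4-diol
Product: 2 4-[(triisopropylsilyl)oxy]but-2-yn-1-ol
Conditions: NaH (1 equiv), THF, 0 °C; TIPSCl (1 equiv), 1 in threefold excess, rt
Reagents that add atoms: chlorotriisopropylsilane, CC(C)[Si](Cl)(C(C)C)C(C)C
Why: Statistical monosilylation of a symmetrical diol through its monosodium alkoxide; the excess diol suppresses the bis-ether and is washed out with water.

Step 2
Reactants: 2 4-[(triisopropylsilyl)oxy]but-2-yn-1-ol
Product: 3 4-[(triisopropylsilyl)oxy]but-2-ynal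
Conditions: activated MnO2, CH2Cl2, rt
Reagents that add atoms: none
Why: Manganese dioxide oxidation of a propargylic alcohol should stop at the ynal and leave the silyl ether alone.

Step 3
Reactants: 4 methyl 2-(bromomethyl)acrylate
Product: 5 2-(bromomethyl)prop-2-en-1-ol
Conditions: DIBAL-H (2.2 equiv), CH2Cl2, −78 °C; Rochelle salt
Reagents that add atoms: none
Why: DIBAL-H 1,2-reduction of the acrylate ester at −78 °C should give the allylic alcohol while the allylic bromide and the alkene stay.

Step 4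
Reactants: 5 2-(bromomethyl)prop-2-en-1-ol
Product: 6 {[2-(bromomethyl)prop-2-en-1-yl]oxy}triethylsilane
Conditions: TESCl, imidazole, CH2Cl2, 0 °C
Reagents that add atoms: chlorotriethylsilane, CC[Si](Cl)(CC)CC
Why: O-Silylation of the primary alcohol at 0 °C should be faster than N-alkylation of imidazole by the allylic bromide.

Step 5
Reactants: 6 {[2-(bromomethyl)prop-2-en-1-yl]oxy}triethylsilane
Product: 8 3-{[(triethylsilyl)oxy]methyl}but-3-enoic acid, via allylmagnesium reagent 7 (not isolated)
Conditions: Mg, THF, 0 °C; CO2, −78 → 0 °C; aq. NaH2PO4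
Reagents that add atoms: carbon dioxide, O=C=O
Why: Grignard formation and carboxylation; the two CH2 termini of the 2-substituted allyl unit are equivalent, so only the β,γ-unsaturated acid can form, and the weakly acidic work-up should keep the TES ether.

Step 6
Reactants: 8 3-{[(triethylsilyl)oxy]methyl}but-3-enoic acid; 9 (S)-4-benzyloxazolidin-2-one
Product: 11 (S)-4-benzyl-3-(3-{[(triethylsilyl)oxy]methyl}but-3-enoyl)oxazolidin-2-one, via mixed pivalic anhydride 10 (not isolated)
Conditions: PivCl, Et3N, THF, −20 °C; then 9, LiCl, −20 °C → rt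
Reagents that add atoms: none
Why: N-Acylation of the Evans auxiliary through the mixed pivalic anhydride at low temperature, so that the β,γ-alkene does not move into conjugation.

Step 7
Reactants: 11 (S)-4-benzyl-3-(3-{[(triethylsilyl)oxy]methyl}but-3-enoyl)oxazolidin-2-one; 3 4-[(triisopropylsilyl)oxy]but-2-ynal
Product: 13 (S)-4-benzyl-3-[(2S,3S)-3-hydroxy-2-(3-{[triethylsilyl]oxy}prop-1-en-2-yl)-6-{[triisopropylsilyl]oxy}hex-4-ynoyl]oxazolidin-2-one, via boron dienolate 12 (not isolated)
Conditions: n-Bu2BOTf, Et3N, CH2Cl2, −78 → 0 °C; 3, −78 → 0 °C; pH 7 buffer, MeOH, H2O2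
Reagents that add atoms: none
Why: Evans syn-aldol reaction: soft enolisation gives the Z(O)-boron dienolate, which reacts at its α-carbon through a Zimmerman–Traxler chair on the face away from the benzyl group, setting C7 and C6 together (C11 and O6 syn).

Step 8
Reactants: 13 syn-aldol adduct
Product: 14 O6-triethylsilyl ether of 13
Conditions: TESOTf, 2,6-lutidine, CH2Cl2, −78 °C
Reagents that add atoms: triethylsilyl triflate, CC[Si](CC)(CC)OS(=O)(=O)C(F)(F)F
Why: Silylation of the secondary propargylic alcohol with the silyl triflate; O6 stays masked until the lactonisation.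

Step 9
Reactants: 14 O6-triethylsilyl ether of 13
Product: 15 (2R,3S)-2-(3-{[triethylsilyl]oxy}prop-1-en-2-yl)-3-[(triethylsilyl)oxy]-6-[(triisopropylsilyl)oxy]hex-4-yn-1-ol
Conditions: LiBH4, MeOH (1 equiv), Et2O, 0 °C
Reagents that add atoms: none
Why: Reductive cleavage of the N-acyloxazolidinone with lithium borohydride gives the C8 primary alcohol without touching C7 and returns the auxiliary.

Step 10
Reactants: 15 primary alcohol
Product: 16 (2S,3S)-2-(3-{[triethylsilyl]oxy}prop-1-en-2-yl)-3-[(triethylsilyl)oxy]-6-[(triisopropylsilyl)oxy]hex-4-ynal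
Conditions: Dess–Martin periodinane, pyridine, CH2Cl2, 0 °C; used crude at once
Reagents that add atoms: none
Why: Buffered Dess–Martin oxidation gives the α-alkenyl aldehyde under non-basic conditions, so that C7 should neither epimerise nor conjugate.

Step 11
Reactants: 16 α-alkenyl aldehyde
Product: 17 (4R,5R,6S)-5-(3-{[triethylsilyl]oxy}prop-1-en-2-yl)-6-[(triethylsilyl)oxy]-9-[(triisopropylsilyl)oxy]nona-1,7-diyn-4-ol
Conditions: allenylmagnesium bromide, (+)-Ipc2BOMe [from (−)-α-pinene], Et2O, −78 °C → rt; 16, −78 °C; NaOH, H2O2, 0 °C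
Reagents that add atoms: allenylmagnesium bromide, C=C=C[Mg]Br
Why: Brown-type asymmetric allenylboration (SE2' through a six-membered chair) gives the homopropargylic alcohol with the terminal alkyne; the (−)-α-pinene-derived reagent is expected to add to the Re face of the aldehyde under reagent control, setting C8 (R).

Step 12
Reactants: 18 ethynyltrimethylsilane
Product: 19 (bromoethynyl)trimethylsilane
Conditions: NBS, AgNO3 (cat.), acetone, rt
Reagents that add atoms: N-bromosuccinimide, O=C1CCC(=O)N1Br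
Why: Silver-catalysed electrophilic bromination of a terminal alkyne.

Step 13
Reactants: 19 (bromoethynyl)trimethylsilane
Product: 20 (Z)-(2-bromovinyl)trimethylsilane
Conditions: dipotassium azodicarboxylate, AcOH, MeOH, 0 °C → rt
Reagents that add atoms: none
Why: cis-Reduction of a 1-bromoalkyne with diimide made in the flask delivers both hydrogens to one face and should give the Z-bromoalkene without cleaving the C–Br bond.

Step 14
Reactants: 17 homopropargylic alcohol (terminal C10≡C1 alkyne); 20 (Z)-(2-bromovinyl)trimethylsilane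
Product: 22 (1E,3Z)-dienylsilane [17 with C14 methyl on C10 and C1 joined to C2H=C3H–SiMe3; (6S,7R,8R)], via alkenylalane 21 (not isolated)
Conditions: AlMe3 (4 equiv), Cp2ZrCl2 (25 mol%), CH2Cl2, 0 °C → rt; volatiles removed; THF, ZnCl2, Pd(PPh3)4 (5 mol%), 20, rt; Rochelle salt
Reagents that add atoms: trimethylaluminium, C[Al](C)C
Why: The Zr/Al methyl species adds Me–Al syn across the terminal alkyne, methyl to the internal carbon C10 and aluminium to C1; the alkenylalane is passed through zinc to palladium, which has inserted into the C–Br bond of 20 with retention, and reductive elimination forms C1–C2. The closest known reaction type is the Negishi zirconium-catalysed carboalumination with in-flask Pd/Zn cross-coupling of the alkenylalane with an alkenyl halide. No ring is closed and no stereocentre is formed; the step fixes the 1E geometry (C9 trans to C2, C14 cis to C2) that becomes the trans oxirane, and the 2Z geometry. It needs regioselectivity and chemoselectivity: the terminal alkyne reacts far faster than the internal C4≡C5 alkyne, which is flanked by two silyloxy-bearing carbons. The free O8–H is taken up as an aluminium alkoxide by the extra AlMe3, and the excess AlMe3 is removed before palladium is added so that no methyl coupling with 20 competes.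

Step 15
Reactants: 22 (1E,3Z)-dienylsilane
Product: 23 (1R,10R)-epoxy alcohol [C1–C10 oxirane, C2=C3 Z-vinylsilane, O8–H free]
Conditions: Shi ketone (D-fructose-derived, 30 mol%), Oxone, K2CO3, Bu4NHSO4, MeCN/dimethoxymethane/aq. borate buffer, 0 °C
Reagents that add atoms: potassium peroxymonosulfate (Oxone), [K+].[O-]S(=O)(=O)OO
Why: Shi asymmetric epoxidation: the chiral dioxirane attacks the electron-rich E-trisubstituted C1=C10 terminus of the diene through a spiro transition state and should give the (1R,10R) oxirane under reagent control, while the Z-vinylsilane and the 1,1-disubstituted alkene are poor substrates.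

Step 16
Reactants: 24 but-2-yn-1-ol
Product: 26 (Z)-3-iodobut-2-en-1-ol, via cyclic vinylalanate 25 (not isolated)
Conditions: Red-Al, THF, 0 °C → rt; I2, −78 → 0 °C
Reagents that add atoms: iodine, II
Why: Hydroxyl-directed trans-hydroalumination puts aluminium on C3 cis to the carbinol in a five-membered alanate, and iodinolysis with retention gives the Z-iodide.

Step 17
Reactants: 26 (Z)-3-iodobut-2-en-1-ol
Product: 27 (Z)-3-iodobut-2-en-1-yl acetate
Conditions: Ac2O, pyridine, DMAP (cat.), CH2Cl2, 0 °C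
Reagents that add atoms: acetic anhydride, CC(=O)OC(C)=O
Why: Acetylation of the primary alcohol, which blocks later lactonisation to the butenolide.

Step 18
Reactants: 27 (Z)-3-iodobut-2-en-1-yl acetate
Product: 28 (Z)-4-acetoxy-2-methylbut-2-enoic acid
Conditions: Pd(OAc)2 (5 mol%), PPh3, CO (1 atm), H2O, Et3N, DMF, rt
Reagents that add atoms: carbon monoxide, [C-]#[O+]; water, O
Why: Palladium-catalysed hydroxycarbonylation of the alkenyl iodide (oxidative addition, CO insertion, hydrolysis of the acylpalladium) keeps the alkene geometry, and insertion into C–I should be much faster than ionisation of the allylic acetate.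

Step 19
Reactants: 23 (1R,10R)-epoxy alcohol; 28 (Z)-4-acetoxy-2-methylbut-2-enoic acid
Product: 30 O8 ester of 23 with the (Z)-4-acetoxy-2-methylbut-2-enoyl group, via Yamaguchi mixed anhydride 29 (not isolated)
Conditions: 28, 2,4,6-trichlorobenzoyl chloride, Et3N, toluene, rt; then 23, DMAP, toluene, rt
Reagents that add atoms: none
Why: Yamaguchi esterification acylates the hindered O8–H through the mixed trichlorobenzoic anhydride, a protocol that keeps angelate-type Z-enoates from isomerising.

Step 20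
Reactants: 30 O8 ester
Product: 31 C6/C12 diol [both TES ethers removed; TIPS ether, vinylsilane, oxirane and esters kept]
Conditions: TBAF, AcOH (1:1), THF, 0 °C
Reagents that add atoms: none
Why: Buffered fluoride should cleave the two triethylsilyl ethers far faster than the triisopropylsilyl ether or the vinyl C–Si bond, and the near-neutral medium spares the oxirane and the esters.

Step 21
Reactants: 31 C6/C12 diol
Product: 34 α-methylene-γ-lactone [O6–C12(=O)–C11(=C13)–C7, trans at C6/C7; TIPS ether, vinylsilane, oxirane kept], via enal 32 (not isolated), via lactol 33 (not isolated)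
Conditions: TEMPO (20 mol%), PhI(OAc)2, CH2Cl2, rt
Reagents that add atoms: none
Why: TEMPO/PhI(OAc)2 oxidative lactonisation: the primary allylic C12 alcohol is oxidised first, the enal is trapped by O6–H as the five-membered lactol, and a second oxidation gives the lactone, while O15 is still protected.

Step 22
Reactants: 34 α-methylene-γ-lactone with Z-vinylsilane
Product: 35 (Z)-alkenyl iodide [34 with iodine in place of SiMe3 at C3]
Conditions: NIS, ClCH2CN/MeCN (4:1), 0 °C, dark
Reagents that add atoms: N-iodosuccinimide, O=C1CCC(=O)N1I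
Why: ipso-Iododesilylation of a Z-vinylsilane in chloroacetonitrile should proceed with retention; the other alkenes are electron-poor and no free hydroxyl is present to take part.

Step 23
Reactants: 35 (Z)-alkenyl iodide
Product: 36 propargylic alcohol [35 with free O15–H]
Conditions: TBAF, AcOH (1:1, excess), THF, 0 °C → rt
Reagents that add atoms: none
Why: Buffered fluoride cleavage of the primary triisopropylsilyl ether frees O15–H without base strong enough to harm the methylene lactone, the acetate or the alkenyl iodide.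

Step 24
Reactants: 36 propargylic alcohol
Product: 37 C4 alkenylstannane [SnBu3 on C4, H on C5, tin cis to C6; C3 iodide kept]
Conditions: [Cp*RuCl]4 (2.5 mol%), Bu3SnH (1.1 equiv, slow addition), CH2Cl2, rt
Reagents that add atoms: tributyltin hydride, CCCC[SnH](CCCC)CCCC
Why: Ruthenium-catalysed trans-hydrostannation steered by the free propargylic O15–H should place tin on the proximal carbon C4 and hydrogen anti on C5, which is the geometry the ring needs.

Step 25
Reactants: 37 C4 alkenylstannane with C3 (Z)-alkenyl iodide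
Product: 38 CNP0103272.1 (target)
Conditions: CuTC (3 equiv), NMP, 0 °C → rt, 1 mM, dark
Reagents that add atoms: none
Why: Copper(I) thiophene-2-carboxylate-mediated Stille-type coupling: tin-to-copper exchange at C4, helped by the neighbouring hydroxyl, and coupling with the C3 iodide with retention at both alkenes closes the ten-membered ring; no palladium is used because of the vinyl oxirane and the allylic acetate.

## Compound list

1 | 2-butyne-1,4-diol | OCC#CCO | starting material
2 | 4-[(triisopropylsilyl)oxy]but-2-yn-1-ol | OCC#CCO[Si](C(C)C)(C(C)C)C(C)C | intermediate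
3 | 4-[(triisopropylsilyl)oxy]but-2-ynal | O=CC#CCO[Si](C(C)C)(C(C)C)C(C)C | intermediate
4 | methyl 2-(bromomethyl)acrylate | C=C(CBr)C(=O)OC | starting material
5 | 2-(bromomethyl)prop-2-en-1-ol | C=C(CBr)CO | intermediate
6 | {[2-(bromomethyl)prop-2-en-1-yl]oxy}triethylsilane | C=C(CBr)CO[Si](CC)(CC)CC | intermediate
7 | (2-{[(triethylsilyl)oxy]methyl}prop-2-en-1-yl)magnesium bromide | C=C(C[Mg]Br)CO[Si](CC)(CC)CC | intermediate
8 | 3-{[(triethylsilyl)oxy]methyl}but-3-enoic acid | C=C(CC(=O)O)CO[Si](CC)(CC)CC | intermediate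
9 | (S)-4-benzyloxazolidin-2-one | O=C1OC[C@H](Cc2ccccc2)N1 | starting material
10 | mixed anhydride of 8 and pivalic acid | C=C(CC(=O)OC(=O)C(C)(C)C)CO[Si](CC)(CC)CC | intermediate
11 | (S)-4-benzyl-3-(3-{[(triethylsilyl)oxy]methyl}but-3-enoyl)oxazolidin-2-one | O=C1OC[C@H](Cc2ccccc2)N1C(=O)CC(=C)CO[Si](CC)(CC)CC | intermediate
12 | Z(O)-dibutylboron dienolate of 11 | O=C1OC[C@H](Cc2ccccc2)N1/C(OB(CCCC)CCCC)=C/C(=C)CO[Si](CC)(CC)CC | intermediate
13 | (S)-4-benzyl-3-[(2S,3S)-3-hydroxy-2-(3-{[triethylsilyl]oxy}prop-1-en-2-yl)-6-{[triisopropylsilyl]oxy}hex-4-ynoyl]oxazolidin-2-one | O=C1OC[C@H](Cc2ccccc2)N1C(=O)[C@@H](C(=C)CO[Si](CC)(CC)CC)[C@H](O)C#CCO[Si](C(C)C)(C(C)C)C(C)C | intermediate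
14 | O6-triethylsilyl ether of 13 [(2S,3S)] | O=C1OC[C@H](Cc2ccccc2)N1C(=O)[C@@H](C(=C)CO[Si](CC)(CC)CC)[C@H](O[Si](CC)(CC)CC)C#CCO[Si](C(C)C)(C(C)C)C(C)C | intermediate
15 | (2R,3S)-2-(3-{[triethylsilyl]oxy}prop-1-en-2-yl)-3-[(triethylsilyl)oxy]-6-[(triisopropylsilyl)oxy]hex-4-yn-1-ol | OC[C@@H](C(=C)CO[Si](CC)(CC)CC)[C@H](O[Si](CC)(CC)CC)C#CCO[Si](C(C)C)(C(C)C)C(C)C | intermediate
16 | (2S,3S)-2-(3-{[triethylsilyl]oxy}prop-1-en-2-yl)-3-[(triethylsilyl)oxy]-6-[(triisopropylsilyl)oxy]hex-4-ynal | O=C[C@@H](C(=C)CO[Si](CC)(CC)CC)[C@H](O[Si](CC)(CC)CC)C#CCO[Si](C(C)C)(C(C)C)C(C)C | intermediate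
17 | (4R,5R,6S)-5-(3-{[triethylsilyl]oxy}prop-1-en-2-yl)-6-[(triethylsilyl)oxy]-9-[(triisopropylsilyl)oxy]nona-1,7-diyn-4-ol (key-step precursor; germacrane 6S,7R,8R) | C#CC[C@@H](O)[C@@H](C(=C)CO[Si](CC)(CC)CC)[C@H](O[Si](CC)(CC)CC)C#CCO[Si](C(C)C)(C(C)C)C(C)C | intermediate
18 | ethynyltrimethylsilane | C#C[Si](C)(C)C | starting material
19 | (bromoethynyl)trimethylsilane | BrC#C[Si](C)(C)C | intermediate
20 | (Z)-(2-bromovinyl)trimethylsilane | Br/C=C\[Si](C)(C)C | intermediate
21 | (E)-C1 dimethylalumino alkenylalane of 17, C14 methyl on C10, O8 as dimethylaluminium alkoxide | C[Al](C)/C=C(C)/C[C@@H](O[Al](C)C)[C@@H](C(=C)CO[Si](CC)(CC)CC)[C@H](O[Si](CC)(CC)CC)C#CCO[Si](C(C)C)(C(C)C)C(C)C | intermediate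
22 | (1E,3Z)-dienylsilane, C14 methyl on C10, O8–H free, configuration at C6–C8 as in 17 (key-step product) | C[Si](C)(C)/C=C\C=C(C)\C[C@@H](O)[C@@H](C(=C)CO[Si](CC)(CC)CC)[C@H](O[Si](CC)(CC)CC)C#CCO[Si](C(C)C)(C(C)C)C(C)C | intermediate
23 | (1R,10R)-epoxy alcohol: C1–C10 oxirane of 22, Z-vinylsilane kept | C[Si](C)(C)/C=C\[C@H]1O[C@]1(C)C[C@@H](O)[C@@H](C(=C)CO[Si](CC)(CC)CC)[C@H](O[Si](CC)(CC)CC)C#CCO[Si](C(C)C)(C(C)C)C(C)C | intermediate
24 | but-2-yn-1-ol | CC#CCO | starting material
25 | sodium 2,2-bis(2-methoxyethoxy)-3-methyl-2,5-dihydro-1,2-oxaaluminol-2-uide (cyclic vinylalanate) | CC1=CCO[Al-]1(OCCOC)OCCOC.[Na+] | intermediate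
26 | (Z)-3-iodobut-2-en-1-ol | C/C(I)=C/CO | intermediate
27 | (Z)-3-iodobut-2-en-1-yl acetate | C/C(I)=C/COC(C)=O | intermediate
28 | (Z)-4-acetoxy-2-methylbut-2-enoic acid | CC(=O)OC/C=C(/C)C(=O)O | intermediate
29 | mixed anhydride of 28 and 2,4,6-trichlorobenzoic acid | CC(=O)OC/C=C(/C)C(=O)OC(=O)c1c(Cl)cc(Cl)cc1Cl | intermediate
30 | O8 (Z)-4-acetoxy-2-methylbut-2-enoate of 23 | C[Si](C)(C)/C=C\[C@H]1O[C@]1(C)C[C@@H](OC(=O)/C(C)=C\COC(C)=O)[C@@H](C(=C)CO[Si](CC)(CC)CC)[C@H](O[Si](CC)(CC)CC)C#CCO[Si](C(C)C)(C(C)C)C(C)C | intermediate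
31 | C6/C12 diol of 30 (TIPS ether kept) | C[Si](C)(C)/C=C\[C@H]1O[C@]1(C)C[C@@H](OC(=O)/C(C)=C\COC(C)=O)[C@@H](C(=C)CO)[C@H](O)C#CCO[Si](C(C)C)(C(C)C)C(C)C | intermediate
32 | C12 enal of 31 (O6–H free) | C[Si](C)(C)/C=C\[C@H]1O[C@]1(C)C[C@@H](OC(=O)/C(C)=C\COC(C)=O)[C@@H](C(=C)C=O)[C@H](O)C#CCO[Si](C(C)C)(C(C)C)C(C)C | intermediate
33 | C12 lactol (both C12 epimers) | C=C1C(O)O[C@H](C#CCO[Si](C(C)C)(C(C)C)C(C)C)[C@H]1[C@H](OC(=O)/C(C)=C\COC(C)=O)C[C@@]2(C)O[C@@H]2/C=C\[Si](C)(C)C | intermediate
34 | α-methylene-γ-lactone with O15-TIPS ether, C4≡C5 alkyne, (1R,10R)-oxirane and Z-vinylsilane | C=C1C(=O)O[C@H](C#CCO[Si](C(C)C)(C(C)C)C(C)C)[C@H]1[C@H](OC(=O)/C(C)=C\COC(C)=O)C[C@@]2(C)O[C@@H]2/C=C\[Si](C)(C)C | intermediate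
35 | C3 (Z)-alkenyl iodide of 34 | C=C1C(=O)O[C@H](C#CCO[Si](C(C)C)(C(C)C)C(C)C)[C@H]1[C@H](OC(=O)/C(C)=C\COC(C)=O)C[C@@]2(C)O[C@@H]2/C=C\I | intermediate
36 | 35 with free O15–H (propargylic alcohol) | C=C1C(=O)O[C@H](C#CCO)[C@H]1[C@H](OC(=O)/C(C)=C\COC(C)=O)C[C@@]2(C)O[C@@H]2/C=C\I | intermediate
37 | C4 tributylstannyl alkene (Sn cis to C6, C15 hydroxymethyl on C4) with C3 (Z)-iodide | C=C1C(=O)O[C@H](/C=C(/CO)[Sn](CCCC)(CCCC)CCCC)[C@H]1[C@H](OC(=O)/C(C)=C\COC(C)=O)C[C@@]2(C)O[C@@H]2/C=C\I | intermediate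
38 | CNP0103272.1, (1R,6R,7R,8R,10R) in germacrane numbering | C=C1C(=O)O[C@@H]2/C=C(CO)\C=C/[C@H]3O[C@]3(C)C[C@@H](OC(=O)/C(C)=C\COC(C)=O)[C@@H]12 | target

## Step count and risks

Total step count: 25. Longest linear sequence: 18 steps (steps 3–11, 14, 15, 19–25, from methyl 2-(bromomethyl)acrylate).

Steps most likely to fail:

1. Step 25. The ten-membered ring may close too slowly, so that protodestannylation of the hindered C4 stannane and intermolecular coupling take over. Fallback: from 37, iododestannylation (I2, CH2Cl2, 0 °C) should give the bis(alkenyl iodide) F1. Its two C–I bonds are then joined by an intramolecular copper(I)-mediated Ullmann-type reductive coupling (CuTC, NMP, high dilution), which needs no tin-to-copper exchange; the fallback returns to the route at 38.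

2. Step 24. The tin hydride may reduce the alkenyl iodide or add to the methylene lactone, or the tin may go to C5. Fallback: from 34, the hydrostannation is run before any alkenyl iodide exists. Buffered TBAF gives the propargylic alcohol F2, and [Cp*RuCl]4/Bu3SnH gives the C4 stannane F3. Iodine at 0 °C replaces tin selectively over silicon to give the C4 iodide F4, and NIS then gives the bis(alkenyl iodide) F1. F1 is closed by the copper(I) reductive coupling described above, and the fallback returns at 38.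

3. Step 22. The electrophile or the β-silyl cation next to the oxirane may open or rearrange the epoxide, and the Z geometry may be lost. Fallback: from 22, the silicon is exchanged before the oxirane exists. Yamaguchi esterification with 28 gives the dienylsilane ester F5, and NIS gives the dienyl iodide F6. Shi epoxidation gives the epoxy iodide F7, and buffered TBAF gives the diol F8. TEMPO/PhI(OAc)2 lactonisation of F8 returns to the route at 35.

## Further compounds

F1 | step 25 | bis(alkenyl iodide): 37 with iodine in place of SnBu3 at C4 | C=C1C(=O)O[C@H](/C=C(/CO)I)[C@H]1[C@H](OC(=O)/C(C)=C\COC(C)=O)C[C@@]2(C)O[C@@H]2/C=C\I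
F2 | step 24 | 34 with free O15–H (vinylsilane kept) | C=C1C(=O)O[C@H](C#CCO)[C@H]1[C@H](OC(=O)/C(C)=C\COC(C)=O)C[C@@]2(C)O[C@@H]2/C=C\[Si](C)(C)C
F3 | step 24 | C4 tributylstannyl alkene with C3 vinylsilane | C=C1C(=O)O[C@H](/C=C(/CO)[Sn](CCCC)(CCCC)CCCC)[C@H]1[C@H](OC(=O)/C(C)=C\COC(C)=O)C[C@@]2(C)O[C@@H]2/C=C\[Si](C)(C)C
F4 | step 24 | C4 alkenyl iodide with C3 vinylsilane | C=C1C(=O)O[C@H](/C=C(/CO)I)[C@H]1[C@H](OC(=O)/C(C)=C\COC(C)=O)C[C@@]2(C)O[C@@H]2/C=C\[Si](C)(C)C
F5 | step 22 | O8 (Z)-4-acetoxy-2-methylbut-2-enoate of 22 | C[Si](C)(C)/C=C\C=C(C)\C[C@@H](OC(=O)/C(C)=C\COC(C)=O)[C@@H](C(=C)CO[Si](CC)(CC)CC)[C@H](O[Si](CC)(CC)CC)C#CCO[Si](C(C)C)(C(C)C)C(C)C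
F6 | step 22 | (1E,3Z)-dienyl iodide: F5 with iodine in place of SiMe3 | I/C=C\C=C(C)\C[C@@H](OC(=O)/C(C)=C\COC(C)=O)[C@@H](C(=C)CO[Si](CC)(CC)CC)[C@H](O[Si](CC)(CC)CC)C#CCO[Si](C(C)C)(C(C)C)C(C)C
F7 | step 22 | (1R,10R)-oxirane of F6 | I/C=C\[C@H]1O[C@]1(C)C[C@@H](OC(=O)/C(C)=C\COC(C)=O)[C@@H](C(=C)CO[Si](CC)(CC)CC)[C@H](O[Si](CC)(CC)CC)C#CCO[Si](C(C)C)(C(C)C)C(C)C
F8 | step 22 | C6/C12 diol of F7 | I/C=C\[C@H]1O[C@]1(C)C[C@@H](OC(=O)/C(C)=C\COC(C)=O)[C@@H](C(=C)CO)[C@H](O)C#CCO[Si](C(C)C)(C(C)C)C(C)C
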